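**Retrosynthetic overview**
- Feature used: on the benzo ring of the 2,2-dimethyl-2H-chromene, the C7 hydroxyl sits ortho to the C6 ketone carbonyl, and C5 on the other side of C6 carries a methoxy group. This pattern is what a C6≡C7 aryne gives after taking up a carboxylic acid, with C5–OMe as the polarising group.
- Last disconnection: the carbonyl next to the anisyl ring is carried as a dimethyl ketal and freed with aqueous acid at the end.
- Key disconnection: C7–O and C6–C(=O) are cut together. This leads back to the 6-trimethylsilyl-7-triflyloxychromene (aryne precursor) and 2,2-dimethoxy-2-(4-methoxyphenyl)acetic acid. No ring is closed in this step.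
- The C6 silicon comes from a C6 bromide by retro-Brook shift, because direct metalation or halogenation of a 7-oxygenated 5-methoxychromene cannot be trusted to tell C6 from C8. Bromine is therefore put on mirror-symmetric methyl 2,6-dihydroxy-4-methoxybenzoate, which has only one possible product, and the ester blocks the future C8 until the pyran ring is on.
- Ring order: both benzene rings are bought, and the pyran ring is the only ring built (prenal annulation with oxa-6π closure, step 2). The ketal acid comes from the keto ester in two steps.

Key step: step 7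

Remark: the target has no stereocentre, no stereogenic axis and no E/Z-isomeric double bond (C3=C4 is locked cis in the pyran ring). There is no enantiomer to select, and no step has to control configuration.
Remark: methyl 2,6-dihydroxy-4-methoxybenzoate, prenal and methyl 2-(4-methoxyphenyl)-2-oxoacetate are assumed to be catalogue chemicals.

**Step 1**
Reactants: 1 methyl 2,6-dihydroxy-4-methoxybenzoate
Product: 2 methyl 3-bromo-2,6-dihydroxy-4-methoxybenzoate
Conditions: NBS (1.0 equiv), MeCN, −20 to 0 °C
Reagents that add atoms: N-bromosuccinimide, O=C1CCC(=O)N1Br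
Why: Electrophilic aromatic bromination of a doubly activated ring: the two free positions of 1 are related by the mirror plane through C1 and C4, so monobromination can give only 2 (Br between an OH and the OMe), and one equivalent of NBS in the cold should hold back a second bromination.

**Step 2**
Reactants: 2 methyl 3-bromo-2,6-dihydroxy-4-methoxybenzoate; 3 3-methylbut-2-enal (prenal)
Product: 5 methyl 6-bromo-7-hydroxy-5-methoxy-2,2-dimethyl-2H-chromene-8-carboxylate, via ortho-quinone methide 4 (not isolated)
Conditions: 3 (2 equiv), ethylenediammonium diacetate (20 mol %), xylene, 140 °C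
Reagents that add atoms: none
Why: Amine-salt-catalysed chromene annulation of a resorcinol with an enal (Knoevenagel-type C–C bond formation, loss of water to 4, oxa-6π electrocyclisation): the ring has a single free carbon, activated by an ortho OH, an ortho OMe and a para OH, and only one hydroxyl next to it, so neither a regioisomer nor a second annulation is possible.

**Step 3**
Reactants: 5 methyl 6-bromo-7-hydroxy-5-methoxy-2,2-dimethyl-2H-chromene-8-carboxylate
Product: 7 6-bromo-5-methoxy-2,2-dimethyl-2H-chromen-7-ol, via chromene-8-carboxylic acid 6 (not isolated)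
Conditions: KOH (8 equiv), ethylene glycol–H2O (4:1), 120 °C; then AcOH to pH 5, 60 °C
Reagents that add atoms: none
Why: Saponification followed by protodecarboxylation: the hindered ester needs hot alkali, which the bromide, the aryl methyl ether and the pyran alkene tolerate, and the 2,4,6-trioxygenated salicylic acid 6 is protonated at its ipso carbon so readily that it should lose CO2 on gentle warming in acetate buffer, uncovering C8–H.

**Step 4**
Reactants: 7 6-bromo-5-methoxy-2,2-dimethyl-2H-chromen-7-ol
Product: 10 5-methoxy-2,2-dimethyl-6-(trimethylsilyl)-2H-chromen-7-yl trifluoromethanesulfonate, via O-trimethylsilyl ether 8 (not isolated), via lithium 6-silylchromen-7-olate 9 (not isolated)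
Conditions: HMDS, THF, 65 °C, then evaporate; n-BuLi (1.1 equiv), THF, −78 °C; Tf2O (1.2 equiv), −78 to 0 °C
Reagents that add atoms: hexamethyldisilazane, C[Si](C)(C)N[Si](C)(C)C; trifluoromethanesulfonic anhydride, O=S(=O)(OS(=O)(=O)C(F)(F)F)C(F)(F)F
Why: Standard conversion of an ortho-bromophenol into an ortho-silylaryl triflate (O-silylation, Br–Li exchange, 1,3 O→C silyl shift or retro-Brook rearrangement, O-triflation of the phenoxide): the bromine dictates where the silicon goes, and exchange at −78 °C is far faster than any attack on the pyran alkene or on C8–H.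

**Step 5**
Reactants: 11 methyl 2-(4-methoxyphenyl)-2-oxoacetate
Product: 12 methyl 2,2-dimethoxy-2-(4-methoxyphenyl)acetate
Conditions: HC(OMe)3 (5 equiv), MeOH, conc. H2SO4 (cat.), reflux
Reagents that add atoms: trimethyl orthoformate, COC(OC)OC
Why: Acid-catalysed ketalisation with the orthoformate as dehydrating agent: only the ketone carbonyl can ketalise, and it passes through an oxocarbenium ion stabilised by the 4-methoxyphenyl group.

**Step 6**
Reactants: 12 methyl 2,2-dimethoxy-2-(4-methoxyphenyl)acetate
Product: 13 2,2-dimethoxy-2-(4-methoxyphenyl)acetic acid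
Conditions: LiOH·H2O (3 equiv), THF–MeOH–H2O, 40 °C; then 1 M HCl to pH 3–4, 0 °C, quick extraction, azeotropic drying (PhMe)
Reagents that add atoms: lithium hydroxide, [Li+].[OH-]
Why: Ester saponification (BAc2): the ketal is inert to base, and a short cold acidification should free the acid without ionising the ketal, whose cation is destabilised by the adjacent carboxyl group.

**Step 7**
Reactants: 10 5-methoxy-2,2-dimethyl-6-(trimethylsilyl)-2H-chromen-7-yl trifluoromethanesulfonate; 13 2,2-dimethoxy-2-(4-methoxyphenyl)acetic acid
Product: 16 1-(7-hydroxy-5-methoxy-2,2-dimethyl-2H-chromen-6-yl)-2,2-dimethoxy-2-(4-methoxyphenyl)ethanone, via chromenyne 14 (not isolated), via C6-caesio aryl ester 15 (not isolated)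
Conditions: 10 (1.5 equiv), CsF (4 equiv), THF (0.02 M), 125 °C, sealed tube; then aq NH4Cl
Reagents that add atoms: none
Why: Fluoride removes the C6 silyl group of 10 with loss of the C7 triflate to give aryne 14, and CsF also converts 13 into its caesium carboxylate. The carboxylate oxygen adds to C7 to give the C6 carbanion 15, which attacks its own ester carbonyl; the strained four-membered alkoxide opens at once to the C6 ketone and the C7 phenoxide, so both new bonds (C7–O and C6–C=O) form in one operation, no ring stays closed and no stereocentre arises. The closest known reaction type is this very one, the insertion of arynes into the C(acyl)–O bond of carboxylic acids (O-arylation, then anionic Fries-type 1,3-acyl shift) in hot dilute THF with CsF; 13 is bulkier at its α-carbon than the acids usually used, but its two α-alkoxy groups raise the electrophilicity of the ester carbonyl. Regioselectivity is required and is secured by the C5 methoxy group, whose inductive pull distorts the aryne so that the nucleophile enters at the remote, unhindered C7 and the charge develops at C6 next to the C5–O bond; the ring oxygen at C8a is one position further away and opposes this only weakly. The acyl shift must also outrun protonation of 15, which is served by high dilution, high temperature, dry reagents and the absence of any α-hydrogen in 13. The ketal is needed because a free ketone would lie within five-membered reach of the C6 carbanion and would divert it to a 3-aryl-3-hydroxybenzofuran-2-one, while the pyran alkene is inert to CsF and is kept from aryne cycloaddition by the dilution.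

**Step 8**
Reactants: 16 1-(7-hydroxy-5-methoxy-2,2-dimethyl-2H-chromen-6-yl)-2,2-dimethoxy-2-(4-methoxyphenyl)ethanone
Product: 17 1-(7-hydroxy-5-methoxy-2,2-dimethyl-2H-chromen-6-yl)-2-(4-methoxyphenyl)ethane-1,2-dione (target)
Conditions: 1 M aq HCl–THF (1:4), 25–40 °C
Reagents that add atoms: water, O
Why: Acid-catalysed ketal hydrolysis: the 4-methoxyphenyl group stabilises the oxocarbenium ion enough for dilute acid to suffice, the large excess of water should also carry on any cyclic mixed ketal formed by reversible capture with the C7 hydroxyl, and the C6 acyl group lowers the basicity of the pyran alkene so that it should survive.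

**Compound list**
1 | methyl 2,6-dihydroxy-4-methoxybenzoate | COC(=O)c1c(O)cc(OC)cc1O | starting material
2 | methyl 3-bromo-2,6-dihydroxy-4-methoxybenzoate | COC(=O)c1c(O)cc(OC)c(Br)c1O | intermediate
3 | 3-methylbut-2-enal (prenal) | CC(C)=CC=O | starting material
4 | methyl 3-bromo-2-hydroxy-4-methoxy-5-(3-methylbut-2-enylidene)-6-oxocyclohexa-1,3-diene-1-carboxylate (ortho-quinone methide, not isolated) | COC(=O)C1=C(O)C(Br)=C(OC)C(=CC=C(C)C)C1=O | intermediate
5 | methyl 6-bromo-7-hydroxy-5-methoxy-2,2-dimethyl-2H-chromene-8-carboxylate | COC(=O)c1c(O)c(Br)c(OC)c2C=CC(C)(C)Oc12 | intermediate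
6 | 6-bromo-7-hydroxy-5-methoxy-2,2-dimethyl-2H-chromene-8-carboxylic acid (not isolated) | OC(=O)c1c(O)c(Br)c(OC)c2C=CC(C)(C)Oc12 | intermediate
7 | 6-bromo-5-methoxy-2,2-dimethyl-2H-chromen-7-ol | COc1c(Br)c(O)cc2OC(C)(C)C=Cc12 | intermediate
8 | (6-bromo-5-methoxy-2,2-dimethyl-2H-chromen-7-yl)oxy-trimethylsilane (not isolated) | COc1c(Br)c(O[Si](C)(C)C)cc2OC(C)(C)C=Cc12 | intermediate
9 | lithium 5-methoxy-2,2-dimethyl-6-(trimethylsilyl)-2H-chromen-7-olate (not isolated) | [Li+].COc1c([Si](C)(C)C)c([O-])cc2OC(C)(C)C=Cc12 | intermediate
10 | 5-methoxy-2,2-dimethyl-6-(trimethylsilyl)-2H-chromen-7-yl trifluoromethanesulfonate | COc1c([Si](C)(C)C)c(OS(=O)(=O)C(F)(F)F)cc2OC(C)(C)C=Cc12 | intermediate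
11 | methyl 2-(4-methoxyphenyl)-2-oxoacetate | COC(=O)C(=O)c1ccc(OC)cc1 | starting material
12 | methyl 2,2-dimethoxy-2-(4-methoxyphenyl)acetate | COC(=O)C(OC)(OC)c1ccc(OC)cc1 | intermediate
13 | 2,2-dimethoxy-2-(4-methoxyphenyl)acetic acid | COc1ccc(C(OC)(OC)C(=O)O)cc1 | intermediate
14 | 5-methoxy-2,2-dimethyl-6,7-didehydro-2H-chromene (aryne, not isolated) | COC1=C2C=CC(C)(C)OC2=CC#C1 | intermediate
15 | caesium salt of the C6 carbanion of 5-methoxy-2,2-dimethyl-2H-chromen-7-yl 2,2-dimethoxy-2-(4-methoxyphenyl)acetate (not isolated) | [Cs+].COc1ccc(cc1)C(OC)(OC)C(=O)Oc1cc2OC(C)(C)C=Cc2c(OC)[c-]1 | intermediate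
16 | 1-(7-hydroxy-5-methoxy-2,2-dimethyl-2H-chromen-6-yl)-2,2-dimethoxy-2-(4-methoxyphenyl)ethanone | COc1ccc(C(OC)(OC)C(=O)c2c(O)cc3OC(C)(C)C=Cc3c2OC)cc1 | intermediate
17 | 1-(7-hydroxy-5-methoxy-2,2-dimethyl-2H-chromen-6-yl)-2-(4-methoxyphenyl)ethane-1,2-dione | COc1ccc(C(=O)C(=O)c2c(O)cc3c(c2OC)C=CC(C)(C)O3)cc1 | target

Total step count: 8. Longest linear sequence: 6 steps (1, 2, 3, 4, 7, 8).

**Steps most likely to fail**

Step 7 carries the main risk.
- What may go wrong: the C6 carbanion may be protonated by bifluoride, traces of water or solvent before the acyl group moves. The crowded acyl group may also transfer too slowly, so the sequence stops after O-arylation. Aryne may further be lost by cycloaddition to the styrene-type alkene of a second molecule.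
- Fallback: it sets out from 7 and 13 and generates the same carbanion in an aprotic medium without an aryne. Esterification (EDC·HCl, DMAP, CH2Cl2, 0 °C to rt) should give 6-bromo-5-methoxy-2,2-dimethyl-2H-chromen-7-yl 2,2-dimethoxy-2-(4-methoxyphenyl)acetate F1. Bromine–lithium exchange (n-BuLi, THF–Et2O, −100 °C) then triggers the known anionic ortho-Fries rearrangement of ortho-haloaryl esters. Aqueous work-up brings the route back at 16.

Step 2 is the next risk.
- What may go wrong: C–C bond formation at a carbon flanked on both sides, in a ring that also carries an ester and a bromine, may be so slow that self-condensation of prenal takes over.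
- Fallback: it sets out from 2 and makes the aryl–carbon bond first. Magnesium-mediated ortho-formylation (MgCl2, Et3N, paraformaldehyde, MeCN, reflux; Casnati–Skattebøl) at the only free carbon should give methyl 3-bromo-5-formyl-2,6-dihydroxy-4-methoxybenzoate F2. Heating F2 with 2-methylprop-1-enylboronic acid and dibenzylamine in dioxane at 90 °C is a Petasis borono-Mannich reaction. Thermal loss of the amine then leads to the same quinone methide 4, and oxa-6π closure returns to the route at 5.

Step 8 is the third risk.
- What may go wrong: the oxocarbenium ion may be intercepted by the neighbouring C7 hydroxyl. This would hold the material in a cyclic mixed-ketal form and call for stronger acid, under which protonation of the pyran alkene begins.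
- Fallback: it sets out from 16 and removes the neighbouring nucleophile first. TBSOTf with 2,6-lutidine in CH2Cl2 at 0 °C should give 1-[7-(tert-butyldimethylsilyloxy)-5-methoxy-2,2-dimethyl-2H-chromen-6-yl]-2,2-dimethoxy-2-(4-methoxyphenyl)ethanone F3. Dilute aqueous acid in THF should then open the ketal directly to 1-[7-(tert-butyldimethylsilyloxy)-5-methoxy-2,2-dimethyl-2H-chromen-6-yl]-2-(4-methoxyphenyl)ethane-1,2-dione F4. Buffered fluoride (TBAF, AcOH, THF, 0 °C) returns to the route at 17.

**Further compounds**
F1 | step 7 | 6-bromo-5-methoxy-2,2-dimethyl-2H-chromen-7-yl 2,2-dimethoxy-2-(4-methoxyphenyl)acetate | COc1ccc(cc1)C(OC)(OC)C(=O)Oc1cc2OC(C)(C)C=Cc2c(OC)c1Br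
F2 | step 2 | methyl 3-bromo-5-formyl-2,6-dihydroxy-4-methoxybenzoate | COC(=O)c1c(O)c(Br)c(OC)c(C=O)c1O
F3 | step 8 | 1-[7-(tert-butyldimethylsilyloxy)-5-methoxy-2,2-dimethyl-2H-chromen-6-yl]-2,2-dimethoxy-2-(4-methoxyphenyl)ethanone | COc1ccc(C(OC)(OC)C(=O)c2c(O[Si](C)(C)C(C)(C)C)cc3OC(C)(C)C=Cc3c2OC)cc1
F4 | step 8 | 1-[7-(tert-butyldimethylsilyloxy)-5-methoxy-2,2-dimethyl-2H-chromen-6-yl]-2-(4-methoxyphenyl)ethane-1,2-dione | COc1ccc(C(=O)C(=O)c2c(O[Si](C)(C)C(C)(C)C)cc3OC(C)(C)C=Cc3c2OC)cc1
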